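The seven-membered ring is disconnected between its CH(2,4-dioxyphenyl) carbon and ring B. This leaves a twofold-symmetric core: ring C, the central benzene, fused to two identical trans-dihydrofurans whose O-bearing C2 (4-oxyphenyl-substituted) and C3 carbons are adjacent. One operation forges both C2–C3 bonds and both dihydrofuran rings: rhodium-carbene insertion into the two 4-methoxybenzylic ether C–H bonds of a ring C bis(aryldiazoacetate). That precursor carries its one-carbon side chain as a diethyl phosphonate, which tolerates the later ester hydrolysis and serves directly for olefination. The C3 esters are then replaced by 3,5-dimethoxyphenyl groups, and acid closes the seven-membered ring before demethylation.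

Key step: step 7

Assumption: Rh2(S-PTTL)4, dirhodium tetrakis[N-phthaloyl-(S)-tert-leucinate], is taken to deliver the 2R sense at both ether carbons; should the sense prove opposite, Rh2(R-PTTL)4 is used with nothing else changed.

Numbering: locants follow benzo[1,2-b:5,4-b']difuran (O1, C2, C3, C3a, C4, C4a, C5, C6, O7, C7a, C8, C8a). C2/C6 are the O–CH(aryl) carbons, C3/C5 their neighbours, and C4 carries the side chain. Ring B is the 3,5-dioxygenated aryl ring that ends up in the seven-membered ring.

Step 1
Reactants: 1 3,5-dihydroxybenzyl alcohol; 2 4-methoxybenzyl chloride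
Product: 3 {3,5-bis[(4-methoxybenzyl)oxy]phenyl}methanol
Conditions: 2 (2.2 equiv), K2CO3, n-Bu4NI (cat.), DMF, 60 °C
Reagents that add atoms: second equivalent of 4-methoxybenzyl chloride 2, COc1ccc(CCl)cc1
Why: Twofold Williamson ether synthesis in which K2CO3 deprotonates only the two phenols, not the benzylic alcohol, and each phenoxide displaces chloride from one molecule of 2 under iodide catalysis.

Step 2
Reactants: 3 {3,5-bis[(4-methoxybenzyl)oxy]phenyl}methanol
Product: 4 1-(bromomethyl)-3,5-bis[(4-methoxybenzyl)oxy]benzene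
Conditions: CBr4, PPh3, CH2Cl2, 0 °C → rt
Reagents that add atoms: carbon tetrabromide, BrC(Br)(Br)Br
Why: Appel bromination converts the primary benzylic alcohol into the bromide under neutral conditions that leave the acid-sensitive 4-methoxybenzyl aryl ethers untouched.

Step 3
Reactants: 4 1-(bromomethyl)-3,5-bis[(4-methoxybenzyl)oxy]benzene; 5 triethyl phosphite
Product: 6 diethyl {3,5-bis[(4-methoxybenzyl)oxy]benzyl}phosphonate
Conditions: neat 5 (excess), 130 °C, EtBr distilled off
Reagents that add atoms: none
Why: Michaelis–Arbuzov reaction in which the phosphite displaces the benzylic bromide and bromide dealkylates the phosphonium intermediate, giving a side chain that is inert to hydroxide, zinc enolates and diazo transfer yet ready for the later olefination.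

Step 4
Reactants: 6 diethyl {3,5-bis[(4-methoxybenzyl)oxy]benzyl}phosphonate
Product: 7 diethyl {2,6-dibromo-3,5-bis[(4-methoxybenzyl)oxy]benzyl}phosphonate
Conditions: NBS (2.05 equiv), MeCN, 0 °C → rt, dark
Reagents that add atoms: N-bromosuccinimide, O=C1CCC(=O)N1Br; second equivalent of N-bromosuccinimide, O=C1CCC(=O)N1Br
Why: Twofold electrophilic aromatic bromination, in which the two ring C positions flanking the side chain are each ortho to one ether oxygen and para to the other, so they react before the less activated anisyl rings and before the crowded position between the two ethers (the usual 4,6-dibromination pattern of resorcinol diethers).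

Step 5
Reactants: 7 diethyl {2,6-dibromo-3,5-bis[(4-methoxybenzyl)oxy]benzyl}phosphonate; 8 methyl bromoacetate
Product: 10 dimethyl 2,2'-{2-[(diethoxyphosphoryl)methyl]-4,6-bis[(4-methoxybenzyl)oxy]-1,3-phenylene}diacetate, via bromozinc ester enolate 9 (not isolated)
Conditions: 8 (3 equiv), Zn dust (Me3SiCl-activated), THF, 40 °C; then 7, Pd2(dba)3 (2.5 mol %), XPhos (10 mol %), THF, 65 °C
Reagents that add atoms: second equivalent of methyl bromoacetate 8, COC(=O)CBr
Why: Twofold Reformatsky–Negishi coupling (palladium-catalysed α-arylation of a zinc ester enolate) in which oxidative addition into each C–Br bond, transmetalation from one molecule of 9 and reductive elimination install the two acetate arms, the mild zinc enolate sparing the phosphonate and the ethers and the bulky biaryl phosphine coping with the ortho-flanked sites.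

Step 6
Reactants: 10 dimethyl 2,2'-{2-[(diethoxyphosphoryl)methyl]-4,6-bis[(4-methoxybenzyl)oxy]-1,3-phenylene}diacetate
Product: 11 dimethyl 2,2'-{2-[(diethoxyphosphoryl)methyl]-4,6-bis[(4-methoxybenzyl)oxy]-1,3-phenylene}bis(2-diazoacetate)
Conditions: p-ABSA (2.6 equiv), DBU (3 equiv), MeCN, 0 °C → rt
Reagents that add atoms: 4-acetamidobenzenesulfonyl azide (p-ABSA), CC(=O)Nc1ccc(cc1)S(=O)(=O)N=[N+]=[N-]; second equivalent of p-ABSA, CC(=O)Nc1ccc(cc1)S(=O)(=O)N=[N+]=[N-]
Why: Twofold Regitz diazo transfer in which DBU deprotonates the two arylacetate methylenes (the benzylic phosphonate is far less acidic) and each enolate takes N2 from one molecule of the sulfonyl azide.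

Step 7
Reactants: 11 dimethyl 2,2'-{2-[(diethoxyphosphoryl)methyl]-4,6-bis[(4-methoxybenzyl)oxy]-1,3-phenylene}bis(2-diazoacetate)
Product: 13 dimethyl (2R,3S,5S,6R)-4-[(diethoxyphosphoryl)methyl]-2,6-bis(4-methoxyphenyl)-2,3,5,6-tetrahydrobenzo[1,2-b:5,4-b']difuran-3,5-dicarboxylate, via monocyclised diazo ester 12 (not isolated)
Conditions: Rh2(S-PTTL)4 (2 mol %), toluene, −40 °C → 0 °C, slow addition of 11
Reagents that add atoms: none
Why: Loss of N2 from each diazo ester at the divalent rhodium centre gives an electrophilic rhodium carbene that inserts into a C–H bond of the adjacent 4-methoxybenzyl ether through a concerted, asynchronous three-centre transition state with hydride-transfer character; the closest known reaction type is the enantioselective intramolecular C–H insertion of methyl 2-(2-benzyloxyphenyl)-2-diazoacetates to cis-2-aryl-2,3-dihydrobenzofuran-3-carboxylates with this catalyst class. Each dihydrofuran ring (O1–C2–C3–C3a–C8a and O7–C6–C5–C4a–C7a) is closed by a 1,5-C–H insertion that joins the carbene carbon (C3 or C5) to the ether methylene carbon (C2 or C6). C2 and C6 are set by the chiral carboxylate pocket of the catalyst, which selects one enantiotopic benzylic hydrogen, whereas C3 and C5 follow from the insertion geometry that places ester and aryl group cis (they are reset later). The site selectivity that is needed is secured by the substrate: the 4-methoxybenzylic ether C–H bond is doubly activated and ideally spaced, while the side-chain CH2 is deactivated by the phosphoryl group and could only close a four-membered ring, and the phosphoryl oxygen can at most add reversibly. Because the two carbene sites are homotopic one catalyst serves both, and a mismatched second insertion ends in a meso diastereomer that is removed by chromatography, which should raise the enantiomeric purity of the twofold-symmetric product.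

Step 8
Reactants: 13 dimethyl (2R,3S,5S,6R)-4-[(diethoxyphosphoryl)methyl]-2,6-bis(4-methoxyphenyl)-2,3,5,6-tetrahydrobenzo[1,2-b:5,4-b']difuran-3,5-dicarboxylate
Product: 15 (2R,3R,5R,6R)-4-[(diethoxyphosphoryl)methyl]-2,6-bis(4-methoxyphenyl)-2,3,5,6-tetrahydrobenzo[1,2-b:5,4-b']difuran-3,5-dicarboxylic acid, via trans-trans dimethyl ester 14 (not isolated)
Conditions: NaOMe (0.3 equiv), MeOH/THF, 25 °C; then LiOH·H2O (excess), H2O, 45 °C; then 1 M HCl to pH 3, 0 °C
Reagents that add atoms: lithium hydroxide, [Li+].[OH-]; second equivalent of lithium hydroxide, [Li+].[OH-]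
Why: Base epimerisation followed by saponification, in which methoxide enolises each ester and reprotonation gives the thermodynamically preferred trans arrangement (3R,5R) before hydroxide cleaves the two methyl esters; C2 and C6 are untouched because ring opening from the enolate would be the reverse of a disfavoured 5-endo-trig closure, the diethyl phosphonate is inert to aqueous hydroxide at this temperature, and any cis acid that remains converges in step 9.

Step 9
Reactants: 15 (2R,3R,5R,6R)-4-[(diethoxyphosphoryl)methyl]-2,6-bis(4-methoxyphenyl)-2,3,5,6-tetrahydrobenzo[1,2-b:5,4-b']difuran-3,5-dicarboxylic acid; 16 1-bromo-3,5-dimethoxybenzene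
Product: 17 diethyl {[(2R,3R,5R,6R)-3,5-bis(3,5-dimethoxyphenyl)-2,6-bis(4-methoxyphenyl)-2,3,5,6-tetrahydrobenzo[1,2-b:5,4-b']difuran-4-yl]methyl}phosphonate
Conditions: 16 (3 equiv), Ir[dF(CF3)ppy]2(dtbbpy)PF6 (2 mol %), NiCl2·glyme (10 mol %), dtbbpy (15 mol %), Cs2CO3, DMF, blue LEDs, 25 °C
Reagents that add atoms: second equivalent of 1-bromo-3,5-dimethoxybenzene 16, COc1cc(Br)cc(OC)c1
Why: Twofold metallaphotoredox decarboxylative arylation of an α-aryl carboxylic acid, in which the excited iridium photocatalyst oxidises each caesium carboxylate, loss of CO2 gives the benzylic C3 (C5) radical, and nickel that has added into the C–Br bond of one molecule of 16 captures it on the face anti to the neighbouring 4-methoxyphenyl group before reductive elimination, so both new centres should be set trans (3R,5R) by substrate control whatever the configuration of the acid.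

Step 10
Reactants: 17 diethyl {[(2R,3R,5R,6R)-3,5-bis(3,5-dimethoxyphenyl)-2,6-bis(4-methoxyphenyl)-2,3,5,6-tetrahydrobenzo[1,2-b:5,4-b']difuran-4-yl]methyl}phosphonate; 18 2,4-dimethoxybenzaldehyde
Product: 19 (2R,3R,5R,6R)-4-[(E)-2-(2,4-dimethoxyphenyl)ethenyl]-3,5-bis(3,5-dimethoxyphenyl)-2,6-bis(4-methoxyphenyl)-2,3,5,6-tetrahydrobenzo[1,2-b:5,4-b']difuran
Conditions: KOtBu, THF, 0 °C → 40 °C
Reagents that add atoms: none
Why: Horner–Wadsworth–Emmons olefination in which the phosphonate-stabilised benzylic carbanion (far more acidic than the diarylmethine C–H bonds) adds to the aldehyde and eliminates diethyl phosphate to give the E-stilbene, whose geometry is in any case erased in step 11.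

Step 11
Reactants: 19 (2R,3R,5R,6R)-4-[(E)-2-(2,4-dimethoxyphenyl)ethenyl]-3,5-bis(3,5-dimethoxyphenyl)-2,6-bis(4-methoxyphenyl)-2,3,5,6-tetrahydrobenzo[1,2-b:5,4-b']difuran
Product: 20 octa-O-methyl ether of the target (seven-membered ring closed from the side-chain CH onto an ortho carbon of one 3,5-dimethoxyphenyl ring; new methine R)
Conditions: MeSO3H, CH2Cl2, −20 °C → 0 °C
Reagents that add atoms: none
Why: Acid-promoted intramolecular Friedel–Crafts alkylation, the known closure of ε-viniferin-type stilbenes to ampelopsin B-type seven-membered rings: protonation at the alkene carbon next to ring C gives the 2,4-dimethoxybenzylic cation, which is attacked by an ortho carbon (ortho and para to methoxy) of either homotopic 3,5-dimethoxyphenyl ring, so a single constitution arises; the new methine should form R, with its aryl group pseudo-axial and away from the ortho methoxy group of ring B (hydrogen trans to the neighbouring dihydrofuran C–H across the seven-membered ring), the reversibility of the ionisation favouring this more stable epimer.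

Step 12
Reactants: 20 octa-O-methyl ether of the target
Product: 21 target CNP0154047.1
Conditions: BBr3 (excess), CH2Cl2, −78 °C → rt; then MeOH/H2O
Reagents that add atoms: none
Why: Lewis-acid ether cleavage in which BBr3 coordinates each aryl methyl ether and bromide removes the methyl group by SN2, as is standard for permethylated resveratrol oligomers; no stereocentre is involved, and any transient opening at a dihydrofuran C–O bond should reclose to the same, more stable trans isomer.

Compound list

1 | 3,5-dihydroxybenzyl alcohol | OCc1cc(O)cc(O)c1 | starting material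
2 | 4-methoxybenzyl chloride | COc1ccc(CCl)cc1 | starting material
3 | {3,5-bis[(4-methoxybenzyl)oxy]phenyl}methanol | OCc1cc(OCc2ccc(OC)cc2)cc(OCc2ccc(OC)cc2)c1 | intermediate
4 | 1-(bromomethyl)-3,5-bis[(4-methoxybenzyl)oxy]benzene | BrCc1cc(OCc2ccc(OC)cc2)cc(OCc2ccc(OC)cc2)c1 | intermediate
5 | triethyl phosphite | CCOP(OCC)OCC | starting material
6 | diethyl {3,5-bis[(4-methoxybenzyl)oxy]benzyl}phosphonate | CCOP(=O)(OCC)Cc1cc(OCc2ccc(OC)cc2)cc(OCc2ccc(OC)cc2)c1 | intermediate
7 | diethyl {2,6-dibromo-3,5-bis[(4-methoxybenzyl)oxy]benzyl}phosphonate | CCOP(=O)(OCC)Cc1c(Br)c(OCc2ccc(OC)cc2)cc(OCc2ccc(OC)cc2)c1Br | intermediate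
8 | methyl bromoacetate | COC(=O)CBr | starting material
9 | (2-methoxy-2-oxoethyl)zinc bromide, BrZnCH2CO2Me (not isolated) | COC(=O)C[Zn]Br | intermediate
10 | dimethyl 2,2'-{2-[(diethoxyphosphoryl)methyl]-4,6-bis[(4-methoxybenzyl)oxy]-1,3-phenylene}diacetate | CCOP(=O)(OCC)Cc1c(CC(=O)OC)c(OCc2ccc(OC)cc2)cc(OCc2ccc(OC)cc2)c1CC(=O)OC | intermediate
11 | dimethyl 2,2'-{2-[(diethoxyphosphoryl)methyl]-4,6-bis[(4-methoxybenzyl)oxy]-1,3-phenylene}bis(2-diazoacetate) | CCOP(=O)(OCC)Cc1c(C(=[N+]=[N-])C(=O)OC)c(OCc2ccc(OC)cc2)cc(OCc2ccc(OC)cc2)c1C(=[N+]=[N-])C(=O)OC | intermediate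
12 | methyl (2R,3S)-5-(1-diazo-2-methoxy-2-oxoethyl)-4-[(diethoxyphosphoryl)methyl]-6-[(4-methoxybenzyl)oxy]-2-(4-methoxyphenyl)-2,3-dihydro-1-benzofuran-3-carboxylate (not isolated) | COc1ccc([C@@H]2Oc3cc(OCc4ccc(OC)cc4)c(C(=[N+]=[N-])C(=O)OC)c(CP(=O)(OCC)OCC)c3[C@@H]2C(=O)OC)cc1 | intermediate
13 | dimethyl (2R,3S,5S,6R)-4-[(diethoxyphosphoryl)methyl]-2,6-bis(4-methoxyphenyl)-2,3,5,6-tetrahydrobenzo[1,2-b:5,4-b']difuran-3,5-dicarboxylate (both rings cis) | COc1ccc([C@@H]2Oc3cc4c(c(CP(=O)(OCC)OCC)c3[C@@H]2C(=O)OC)[C@H](C(=O)OC)[C@H](c2ccc(OC)cc2)O4)cc1 | intermediate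
14 | dimethyl (2R,3R,5R,6R)-4-[(diethoxyphosphoryl)methyl]-2,6-bis(4-methoxyphenyl)-2,3,5,6-tetrahydrobenzo[1,2-b:5,4-b']difuran-3,5-dicarboxylate (both rings trans; not isolated) | COc1ccc([C@@H]2Oc3cc4c(c(CP(=O)(OCC)OCC)c3[C@H]2C(=O)OC)[C@@H](C(=O)OC)[C@H](c2ccc(OC)cc2)O4)cc1 | intermediate
15 | (2R,3R,5R,6R)-4-[(diethoxyphosphoryl)methyl]-2,6-bis(4-methoxyphenyl)-2,3,5,6-tetrahydrobenzo[1,2-b:5,4-b']difuran-3,5-dicarboxylic acid | COc1ccc([C@@H]2Oc3cc4c(c(CP(=O)(OCC)OCC)c3[C@H]2C(=O)O)[C@@H](C(=O)O)[C@H](c2ccc(OC)cc2)O4)cc1 | intermediate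
16 | 1-bromo-3,5-dimethoxybenzene | COc1cc(Br)cc(OC)c1 | starting material
17 | diethyl {[(2R,3R,5R,6R)-3,5-bis(3,5-dimethoxyphenyl)-2,6-bis(4-methoxyphenyl)-2,3,5,6-tetrahydrobenzo[1,2-b:5,4-b']difuran-4-yl]methyl}phosphonate | COc1ccc([C@@H]2Oc3cc4c(c(CP(=O)(OCC)OCC)c3[C@H]2c2cc(OC)cc(OC)c2)[C@@H](c2cc(OC)cc(OC)c2)[C@H](c2ccc(OC)cc2)O4)cc1 | intermediate
18 | 2,4-dimethoxybenzaldehyde | COc1ccc(C=O)c(OC)c1 | starting material
19 | (2R,3R,5R,6R)-4-[(E)-2-(2,4-dimethoxyphenyl)ethenyl]-3,5-bis(3,5-dimethoxyphenyl)-2,6-bis(4-methoxyphenyl)-2,3,5,6-tetrahydrobenzo[1,2-b:5,4-b']difuran | COc1ccc([C@@H]2Oc3cc4c(c(/C=C/c5ccc(OC)cc5OC)c3[C@H]2c2cc(OC)cc(OC)c2)[C@@H](c2cc(OC)cc(OC)c2)[C@H](c2ccc(OC)cc2)O4)cc1 | intermediate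
20 | octa-O-methyl ether of the target: both dihydrofurans trans (2R,3R), seven-membered ring through CH2–CH(2,4-dimethoxyphenyl) onto ring B, methine R | COc1ccc([C@@H]2Oc3cc4c5c(c3[C@H]2c2cc(OC)cc(OC)c2)C[C@H](c2ccc(OC)cc2OC)c2c(OC)cc(OC)cc2[C@H]5[C@H](c2ccc(OC)cc2)O4)cc1 | intermediate
21 | CNP0154047.1, the octaphenol corresponding to 20 | Oc1ccc([C@@H]2Oc3cc4c5c(c3[C@H]2c2cc(O)cc(O)c2)C[C@H](c2ccc(O)cc2O)c2c(O)cc(O)cc2[C@H]5[C@H](c2ccc(O)cc2)O4)cc1 | target

Total step count: 12. Longest linear sequence: 12 steps (1 → 21); 2, 5, 8, 16 and 18 are purchased.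

Steps most likely to fail

Step 7 (double C–H insertion). The second carbene may form while the first site is still uncyclised, so intermolecular carbene–diazo coupling can compete. Crowding by the flanking side chain may also slow insertion, erode the enantio- and diastereocontrol of the twofold event, or let the phosphoryl oxygen hold the carbene. The fallback performs the two insertions one at a time, each then being the precedented single event. From 10, diazo transfer with about one equivalent of p-ABSA/DBU should give the mono(diazoacetate) F1, with unreacted 10 recycled. Rh2(S-PTTL)4 in toluene then closes the first ring to the cis-dihydrofuran monoacetate F2. A second diazo transfer, which can only take place at the remaining arylacetate CH2, converts F2 into 12. A second insertion, for which catalyst and temperature can be tuned separately, gives 13, where the route is rejoined. Any base epimerisation at C3 of the first ring is without consequence, because step 8 equilibrates that centre.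

Step 9 (double decarboxylative arylation). Capture of the hindered benzylic radical by nickel may be slow. That would allow protodecarboxylation, radical dimerisation, β-hydride loss to a benzofuran (which erases C2), or a stalled second arylation. The fallback activates the acid thermally as a redox-active ester and couples it with an arylzinc reagent. From 15, N-hydroxyphthalimide and N,N'-diisopropylcarbodiimide (DMAP cat., CH2Cl2) give the bis(N-acyloxyphthalimide) F3. In parallel, 16 is converted with Mg and LiCl in THF into (3,5-dimethoxyphenyl)magnesium bromide F4, which ZnCl2 transmetalates to (3,5-dimethoxyphenyl)zinc chloride F5. NiCl2·glyme with 4,4'-di-tert-butyl-2,2'-bipyridine in THF/DMF at 25 °C then couples F3 with F5, with loss of CO2 and phthalimide, to give 17, where the route is rejoined.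

Step 5 (double Reformatsky–Negishi coupling). Transmetalation of the zinc enolate and reductive elimination from the palladium enolate may be slow at the two doubly ortho-flanked, electron-rich aryl positions, leading to mono-coupling and protodebromination. The fallback replaces the enolate by an allyl group and oxidises afterwards. From 7, twofold Stille allylation (Bu3SnCH2CH=CH2, Pd(P(t-Bu)3)2, CsF, dioxane, 100 °C) gives the 2,6-diallyl phosphonate F6. Lemieux–Johnson cleavage (OsO4 cat., NaIO4, 2,6-lutidine, dioxane/H2O) gives the bis(arylacetaldehyde) F7. Pinnick oxidation (NaClO2, NaH2PO4, 2-methyl-2-butene, t-BuOH/H2O) gives the diacid F8, and Me3SiCHN2 in toluene/MeOH returns the route at 10.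

Further compounds

F1 | step 7 | methyl 2-diazo-2-{2-[(diethoxyphosphoryl)methyl]-3-(2-methoxy-2-oxoethyl)-4,6-bis[(4-methoxybenzyl)oxy]phenyl}acetate | CCOP(=O)(OCC)Cc1c(C(=[N+]=[N-])C(=O)OC)c(OCc2ccc(OC)cc2)cc(OCc2ccc(OC)cc2)c1CC(=O)OC
F2 | step 7 | methyl (2R,3S)-4-[(diethoxyphosphoryl)methyl]-5-(2-methoxy-2-oxoethyl)-6-[(4-methoxybenzyl)oxy]-2-(4-methoxyphenyl)-2,3-dihydro-1-benzofuran-3-carboxylate | COc1ccc([C@@H]2Oc3cc(OCc4ccc(OC)cc4)c(CC(=O)OC)c(CP(=O)(OCC)OCC)c3[C@@H]2C(=O)OC)cc1
F3 | step 9 | bis(1,3-dioxoisoindolin-2-yl) (2R,3R,5R,6R)-4-[(diethoxyphosphoryl)methyl]-2,6-bis(4-methoxyphenyl)-2,3,5,6-tetrahydrobenzo[1,2-b:5,4-b']difuran-3,5-dicarboxylate | COc1ccc([C@@H]2Oc3cc4c(c(CP(=O)(OCC)OCC)c3[C@H]2C(=O)ON2C(=O)c3ccccc3C2=O)[C@@H](C(=O)ON2C(=O)c3ccccc3C2=O)[C@H](c2ccc(OC)cc2)O4)cc1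
F4 | step 9 | (3,5-dimethoxyphenyl)magnesium bromide | COc1cc([Mg]Br)cc(OC)c1
F5 | step 9 | (3,5-dimethoxyphenyl)zinc chloride | COc1cc([Zn]Cl)cc(OC)c1
F6 | step 5 | diethyl {2,6-diallyl-3,5-bis[(4-methoxybenzyl)oxy]benzyl}phosphonate | CCOP(=O)(OCC)Cc1c(CC=C)c(OCc2ccc(OC)cc2)cc(OCc2ccc(OC)cc2)c1CC=C
F7 | step 5 | diethyl {3,5-bis[(4-methoxybenzyl)oxy]-2,6-bis(2-oxoethyl)benzyl}phosphonate | CCOP(=O)(OCC)Cc1c(CC=O)c(OCc2ccc(OC)cc2)cc(OCc2ccc(OC)cc2)c1CC=O
F8 | step 5 | 2,2'-{2-[(diethoxyphosphoryl)methyl]-4,6-bis[(4-methoxybenzyl)oxy]-1,3-phenylene}diacetic acid | CCOP(=O)(OCC)Cc1c(CC(=O)O)c(OCc2ccc(OC)cc2)cc(OCc2ccc(OC)cc2)c1CC(=O)O
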